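**Retrosynthetic overview**

1. Labels: ring C = central arene (C9b bears the CH2 C8b, C10b bears the CH C8a, C11b and C13b bear the two furan oxygens, C14b bears C8c); ring A = dioxygenated arene fused to the seven-membered ring; C7a/C8a and C7c/C8c = methines of dihydrofurans 1 and 2; C7b = ArCH of the seven-membered ring.
2. Target ⇐ octabenzyl ether 33 ⇐ dihydrofuran 2, then dihydrofuran 1, each by [4+1] annulation of an o-quinone methide with a 4-(benzyloxy)benzyl sulfonium ylide ⇐ dibenzocycloheptenone 18.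
3. Key disconnection C10b–C8a (together with C9b–C8b): acyl-alkylation of 3,5-bis(methoxymethoxy)benzyne with the enantioenriched 3-aryl-1-indanone-2-carboxylate 12, which expands the five-membered ring to the seven-membered ring.
4. Enabling feature: C9b and C10b are adjacent ring C carbons holding the two ends of the seven-membered ring, and C10b lies next to the oxygen-bearing C11b (the pattern a 3-alkoxyaryne delivers); C8a, two ring A carbons, C7b and C8b are the five ring atoms of a 1-indanone with C8a as the carbonyl carbon.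
5. Ring order: ring A-fused indanone (asymmetric Nazarov, sets C7b) → seven-membered ring (aryne insertion) → dihydrofuran 1 (C8a/C7a controlled by C7b) → dihydrofuran 2 (C8c/C7c controlled by a chiral sulfonium ylide).

Key step: step 8

Assumption: the ligand and sulfide enantiomers in steps 7 and 19 are the ones that give the configurations the target requires, and the benzyl group on sulfur in 30 is exo; both antipodes of the bis(oxazoline) ligand and of isothiocineole are equally available.

**Route**

Step 1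
Reactants: 1 phloroglucinol
Product: 2 3,5-bis(methoxymethoxy)phenol
Conditions: MOMCl (2.0 equiv), i-Pr2NEt, CH2Cl2/DMF, 0 → 23 °C; chromatography
Reagents that add atoms: chloromethyl methyl ether, COCCl
Why: Williamson-type O-alkylation of the symmetric triphenol should give the bis-ether as the main component of a statistical mixture, from which the mono- and tris-ethers are separated.

Step 2
Reactants: 2 3,5-bis(methoxymethoxy)phenol
Product: 3 3,5-bis(methoxymethoxy)phenyl N-isopropylcarbamate
Conditions: i-PrNCO, Et3N (cat.), CH2Cl2, 23 °C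
Reagents that add atoms: isopropyl isocyanate, CC(C)N=C=O
Why: Addition of the phenol to the isocyanate installs the carbamate that directs ortho-metalation and is later removed under mild base.

Step 3
Reactants: 3 3,5-bis(methoxymethoxy)phenyl N-isopropylcarbamate
Product: 5 3,5-bis(methoxymethoxy)-2-(trimethylsilyl)phenyl N-isopropylcarbamate, via N-silyl carbamate 4 (not isolated)
Conditions: TBSOTf, TMEDA, Et2O, 0 → 23 °C; n-BuLi, TMEDA, −78 °C; TMSCl, −78 → 23 °C; aq. NaHSO4
Reagents that add atoms: chlorotrimethylsilane, C[Si](C)(C)Cl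
Why: Directed ortho-metalation: after in situ N-silylation the carbamate and the neighbouring OMOM group jointly direct lithiation to C2 (equivalent to C6), in preference to the position between the two OMOM groups, and TMSCl traps the aryllithium.

Step 4
Reactants: 5 3,5-bis(methoxymethoxy)-2-(trimethylsilyl)phenyl N-isopropylcarbamate
Product: 7 3,5-bis(methoxymethoxy)-2-(trimethylsilyl)phenyl trifluoromethanesulfonate, via silylphenol 6 (not isolated)
Conditions: DBU, Et2NH, MeCN, 40 °C; then PhNTf2, 23 °C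
Reagents that add atoms: N-phenylbis(trifluoromethanesulfonimide), O=S(=O)(N(c1ccccc1)S(=O)(=O)C(F)(F)F)C(F)(F)F
Why: E1cB cleavage of the N-monosubstituted carbamate (isocyanate scavenged by Et2NH) releases the phenoxide, which is triflated in the same flask to the ortho-silylaryl triflate.

Step 5
Reactants: 8 1-[3,5-bis(benzyloxy)phenyl]ethan-1-one
Product: 9 methyl 3-[3,5-bis(benzyloxy)phenyl]-3-oxopropanoate
Conditions: NaH, (MeO)2CO, THF, 65 °C; aq. HCl
Reagents that add atoms: dimethyl carbonate, COC(=O)OC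
Why: Crossed Claisen condensation of the ketone enolate with dimethyl carbonate, driven by deprotonation of the β-keto ester.

Step 6
Reactants: 9 methyl 3-[3,5-bis(benzyloxy)phenyl]-3-oxopropanoate; 10 2,4-bis(benzyloxy)benzaldehyde
Product: 11 methyl 2-[3,5-bis(benzyloxy)benzoyl]-3-[2,4-bis(benzyloxy)phenyl]prop-2-enoate (E/Z mixture)
Conditions: piperidine (cat.), AcOH (cat.), benzene, 80 °C, Dean–Stark
Reagents that add atoms: none
Why: Knoevenagel condensation of the active methylene compound with the aromatic aldehyde under azeotropic removal of water.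

Step 7
Reactants: 11 methyl 2-[3,5-bis(benzyloxy)benzoyl]-3-[2,4-bis(benzyloxy)phenyl]prop-2-enoate
Product: 12 methyl (3S)-4,6-bis(benzyloxy)-3-[2,4-bis(benzyloxy)phenyl]-1-oxo-2,3-dihydro-1H-indene-2-carboxylate
Conditions: Cu(OTf)2 (10 mol %), Ph-BOX (12 mol %, the enantiomer that gives (3S)-12), ClCH2CH2Cl, 40 °C
Reagents that add atoms: none
Why: Lewis acid-catalysed Nazarov cyclization (4π conrotatory closure of the chelated aryl vinyl β-keto ester onto the ring A carbon ortho and para to the benzyloxy groups), in which the chelate of Cu(OTf)2 with the chiral bis(oxazoline) fixes the sense of conrotation and so sets C7b (S); the E/Z isomers interconvert under the Lewis acid, and C2 is protonated trans but stays epimerizable.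

Step 8
Reactants: 7 3,5-bis(methoxymethoxy)-2-(trimethylsilyl)phenyl trifluoromethanesulfonate; 12 methyl (3S)-4,6-bis(benzyloxy)-3-[2,4-bis(benzyloxy)phenyl]-1-oxo-2,3-dihydro-1H-indene-2-carboxylate
Product: 15 methyl (10S)-7,9-bis(benzyloxy)-10-[2,4-bis(benzyloxy)phenyl]-2,4-bis(methoxymethoxy)-5-oxo-10,11-dihydro-5H-dibenzo[a,d][7]annulene-11-carboxylate, via aryne 13 (not isolated), via benzocyclobutenoxide 14 (not isolated)
Conditions: CsF (3 equiv), MeCN, 80 °C; 7 (1.3 equiv)
Reagents that add atoms: none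
Why: Fluoride unmasks aryne 13 from 7 and forms the cesium enolate of 12; the enolate carbon C8b adds to the aryne carbon remote from the flanking OMOM group (C9b), and the resulting aryl anion at C10b closes onto the indanone carbonyl C8a (4-exo-trig, forming the C10b–C8a bond) to give benzocyclobutenoxide 14, whose C8a–C8b bond then cleaves in a retro-aldol sense to an ester-stabilized carbanion, so that the five-membered ring is expanded by two carbons. The closest known reaction is the acyl-alkylation of arynes with cyclic β-keto esters (two-carbon ring expansion to benzannulated medium rings), which is established for 3-alkoxy- and 3,5-dialkoxybenzynes. The C10b–C8a bond closes the transient four-membered ring and, after fragmentation, is the ring-closing bond of the seven-membered ring. No stereocenter of the target is created: C7b is not enolizable and is carried through unchanged, while the new ester-bearing C8b center is epimerizable and disappears in step 10. The step needs regioselectivity (enolate carbon on C9b, acyl group on C10b), which the inductively withdrawing OMOM group beside the triple bond secures by making the distal aryne carbon the electrophilic one and placing the carbanion next to the C–O bond; the second OMOM group is meta to the attacked carbon, and the quaternary α-carbon formed on C-arylation leaves the aryl anion no proton to take, so acyl transfer follows.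

Step 9
Reactants: 15 methyl (10S)-…-5-oxo-dibenzo[a,d][7]annulene-11-carboxylate
Product: 16 the corresponding 11-carboxylic acid
Conditions: LiOH·H2O, THF/MeOH/H2O, 50 °C; aq. HCl
Reagents that add atoms: lithium hydroxide, [Li+].[OH-]
Why: Saponification of the methyl ester; the diaryl ketone is non-enolizable, C7b is not acidic, and the C8b epimers converge in the next step.

Step 10
Reactants: 16 the 11-carboxylic acid
Product: 18 (10S)-7,9-bis(benzyloxy)-10-[2,4-bis(benzyloxy)phenyl]-2,4-bis(methoxymethoxy)-10,11-dihydro-5H-dibenzo[a,d][7]annulen-5-one, via Barton ester 17 (not isolated)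
Conditions: 1-hydroxypyridine-2(1H)-thione, EDC·HCl, DMAP (cat.), CH2Cl2, 0 °C, dark; then t-BuSH, hν (visible), 23 °C
Reagents that add atoms: none
Why: Barton reductive decarboxylation (radical chain): the thiohydroxamate ester fragments to the benzylic C8b radical, which abstracts hydrogen from the thiol and leaves C7b untouched.

Step 11
Reactants: 18 the bis(methoxymethoxy) ketone
Product: 19 (10S)-7,9-bis(benzyloxy)-10-[2,4-bis(benzyloxy)phenyl]-2,4-dihydroxy-10,11-dihydro-5H-dibenzo[a,d][7]annulen-5-one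
Conditions: HCl (conc., cat.), MeOH/THF, 50 °C
Reagents that add atoms: none
Why: Acid-catalysed cleavage of both methoxymethyl acetals by transacetalization to dimethoxymethane; benzyl ethers and the ketone are stable.

Step 12
Reactants: 19 the 2,4-dihydroxy ketone
Product: 20 the 2,4-bis(tert-butoxycarbonyloxy) ketone
Conditions: Boc2O (3 equiv), DMAP (cat.), Et3N, CH2Cl2, 23 °C
Reagents that add atoms: di-tert-butyl dicarbonate, CC(C)(C)OC(=O)OC(=O)OC(C)(C)C
Why: DMAP-catalysed carbonate formation on both phenols; the C11b carbonate is the transferable group for o-quinone methide generation and the C13b carbonate is a protecting group.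

Step 13
Reactants: 21 tetrahydrothiophene; 22 4-(benzyloxy)benzyl bromide
Product: 23 1-[4-(benzyloxy)benzyl]tetrahydrothiophenium tetrafluoroborate
Conditions: NaBF4, CH2Cl2/H2O, 23 °C
Reagents that add atoms: sodium tetrafluoroborate, [Na+].F[B-](F)(F)F
Why: S-Alkylation of the sulfide by the benzylic bromide with exchange to the non-nucleophilic tetrafluoroborate, which prevents reversal.

Step 14
Reactants: 20 the 2,4-bis(tert-butoxycarbonyloxy) ketone; 23 1-[4-(benzyloxy)benzyl]tetrahydrothiophenium tetrafluoroborate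
Product: 25 dihydrofuran-1 tetracycle (C13b carbonate; 7aS,8aS,7bS), via o-quinone methide 24 (not isolated)
Conditions: LiAlH(Ot-Bu)3 (1.1 equiv), THF, −78 → −40 °C; then ylide from 23 and LiN(SiMe3)2 (THF, −78 °C); −78 → 0 °C
Reagents that add atoms: none
Why: Anionic o-quinone methide generation (hydride reduction of the ketone, O→O transfer of the neighbouring Boc group, loss of tert-butyl carbonate) followed by [4+1] annulation with the benzylic sulfonium ylide: the ylide carbon should add to C8a on the face opposite the C7b aryl group (pseudo-axial because of A(1,3) strain with the ring A benzyloxy group), which gives 8aS, and SN2 closure of the phenoxide on C7a with loss of tetrahydrothiophene gives the trans-dihydrofuran (7aS); the remote C13b carbonate is untouched.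

Step 15
Reactants: 25 dihydrofuran-1 tetracycle (C13b carbonate)
Product: 26 dihydrofuran-1 tetracycle (C13b phenol)
Conditions: K2CO3, MeOH/THF, 23 °C
Reagents that add atoms: none
Why: Mild base-catalysed methanolysis of the aryl carbonate frees the C13b phenol without touching benzyl ethers or the dihydrofuran.

Step 16
Reactants: 26 dihydrofuran-1 tetracycle (C13b phenol)
Product: 27 the C14b carbaldehyde of 26
Conditions: MgCl2, Et3N, (CH2O)n, THF, 65 °C
Reagents that add atoms: paraformaldehyde (as formaldehyde), C=O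
Why: Magnesium phenoxide-directed ortho-formylation is specific for the only free phenol and should enter at C14b, the ortho position para to the furan oxygen, and not at the position flanked by two oxygens, as with 3-alkoxyphenols.

Step 17
Reactants: 27 the C14b carbaldehyde
Product: 28 the C13b tert-butyl carbonate of 27
Conditions: Boc2O, DMAP (cat.), Et3N, CH2Cl2, 23 °C
Reagents that add atoms: di-tert-butyl dicarbonate, CC(C)(C)OC(=O)OC(=O)OC(C)(C)C
Why: Carbonate formation on the salicylaldehyde hydroxyl installs the transferable group for the second o-quinone methide generation.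

Step 18
Reactants: 29 isothiocineole; 22 4-(benzyloxy)benzyl bromide
Product: 30 S-[4-(benzyloxy)benzyl]isothiocineolium tetrafluoroborate
Conditions: NaBF4, CH2Cl2/H2O, 23 °C
Reagents that add atoms: sodium tetrafluoroborate, [Na+].F[B-](F)(F)F
Why: S-Alkylation of the rigid bicyclic sulfide on its exposed lone pair should give one sulfonium diastereomer, isolated as the tetrafluoroborate.

Step 19
Reactants: 28 the C13b carbonate aldehyde; 30 S-[4-(benzyloxy)benzyl]isothiocineolium tetrafluoroborate; 31 1,3-bis(benzyloxy)-5-bromobenzene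
Product: 33 octa-O-benzyl ether of the target, via o-quinone methide 32 (not isolated)
Conditions: ArMgBr (from 31, Mg, THF), THF, −78 °C; then ylide from 30 (whichever enantiomer leads to the 7cR,8cR product) and LiN(SiMe3)2 (THF, −78 °C); −78 → −20 °C
Reagents that add atoms: none
Why: The same anionic o-quinone methide/[4+1] annulation, now triggered by addition of the aryl Grignard reagent to the aldehyde and Boc transfer from the adjacent C13b oxygen: the isothiocineole-derived ylide should add through a single face as in its epoxidations, and anti addition to the o-quinone methide with invertive ring closure gives the trans-(7cR,8cR) dihydrofuran, any wrong-sense adduct being a separable diastereomer because the core is already a single enantiomer.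

Step 20
Reactants: 33 octa-O-benzyl ether of the target
Product: 34 target
Conditions: H2 (1 atm), Pd/C, EtOAc/MeOH, 23 °C
Reagents that add atoms: none
Why: Hydrogenolysis of the eight benzyl ethers under neutral conditions; the cyclic benzylic C–O bonds of the two dihydrofurans should be cleaved much more slowly, and no stereocenter is touched.

**Compound list**

1 | phloroglucinol | Oc1cc(O)cc(O)c1 | starting material
2 | 3,5-bis(methoxymethoxy)phenol | COCOc1cc(O)cc(OCOC)c1 | intermediate
3 | 3,5-bis(methoxymethoxy)phenyl N-isopropylcarbamate | CC(C)NC(=O)Oc1cc(OCOC)cc(OCOC)c1 | intermediate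
4 | N-(tert-butyldimethylsilyl) derivative of 3 | CC(C)N([Si](C)(C)C(C)(C)C)C(=O)Oc1cc(OCOC)cc(OCOC)c1 | intermediate (not isolated)
5 | 3,5-bis(methoxymethoxy)-2-(trimethylsilyl)phenyl N-isopropylcarbamate | CC(C)NC(=O)Oc1cc(OCOC)cc(OCOC)c1[Si](C)(C)C | intermediate
6 | 3,5-bis(methoxymethoxy)-2-(trimethylsilyl)phenol | Oc1cc(OCOC)cc(OCOC)c1[Si](C)(C)C | intermediate (not isolated)
7 | 3,5-bis(methoxymethoxy)-2-(trimethylsilyl)phenyl trifluoromethanesulfonate | FC(F)(F)S(=O)(=O)Oc1cc(OCOC)cc(OCOC)c1[Si](C)(C)C | intermediate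
8 | 1-[3,5-bis(benzyloxy)phenyl]ethan-1-one | CC(=O)c1cc(OCc2ccccc2)cc(OCc2ccccc2)c1 | starting material
9 | methyl 3-[3,5-bis(benzyloxy)phenyl]-3-oxopropanoate | COC(=O)CC(=O)c1cc(OCc2ccccc2)cc(OCc2ccccc2)c1 | intermediate
10 | 2,4-bis(benzyloxy)benzaldehyde | O=Cc1ccc(OCc2ccccc2)cc1OCc1ccccc1 | starting material
11 | methyl 2-[3,5-bis(benzyloxy)benzoyl]-3-[2,4-bis(benzyloxy)phenyl]prop-2-enoate (E/Z mixture) | COC(=O)C(=Cc1ccc(OCc2ccccc2)cc1OCc1ccccc1)C(=O)c1cc(OCc2ccccc2)cc(OCc2ccccc2)c1 | intermediate
12 | methyl (3S)-4,6-bis(benzyloxy)-3-[2,4-bis(benzyloxy)phenyl]-1-oxo-2,3-dihydro-1H-indene-2-carboxylate (C2 epimers and enol in equilibrium, 2,3-trans favoured) | COC(=O)C1C(=O)c2cc(OCc9ccccc9)cc(OCc9ccccc9)c2[C@@H]1c1ccc(OCc9ccccc9)cc1OCc9ccccc9 | intermediate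
13 | 3,5-bis(methoxymethoxy)benzyne | COCOC1=CC(OCOC)=CC#C1 | intermediate (not isolated)
14 | cesium benzocyclobutenoxide formed from 12 and 13 (four-membered ring C9b–C8b–C8a–C10b; C8a and C8b transient) | [Cs+].[O-]C12c3cc(OCc9ccccc9)cc(OCc9ccccc9)c3[C@H](c3ccc(OCc9ccccc9)cc3OCc9ccccc9)C1(C(=O)OC)c1cc(OCOC)cc(OCOC)c12 | intermediate (not isolated)
15 | methyl (10S)-7,9-bis(benzyloxy)-10-[2,4-bis(benzyloxy)phenyl]-2,4-bis(methoxymethoxy)-5-oxo-10,11-dihydro-5H-dibenzo[a,d][7]annulene-11-carboxylate (C11 epimers) | COCOc1cc(OCOC)cc2c1C(=O)c1cc(OCc9ccccc9)cc(OCc9ccccc9)c1[C@H](c1ccc(OCc9ccccc9)cc1OCc9ccccc9)C2C(=O)OC | intermediate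
16 | (10S)-7,9-bis(benzyloxy)-10-[2,4-bis(benzyloxy)phenyl]-2,4-bis(methoxymethoxy)-5-oxo-10,11-dihydro-5H-dibenzo[a,d][7]annulene-11-carboxylic acid (C11 epimers) | COCOc1cc(OCOC)cc2c1C(=O)c1cc(OCc9ccccc9)cc(OCc9ccccc9)c1[C@H](c1ccc(OCc9ccccc9)cc1OCc9ccccc9)C2C(=O)O | intermediate
17 | 2-thioxopyridin-1(2H)-yl ester of 16 | COCOc1cc(OCOC)cc2c1C(=O)c1cc(OCc9ccccc9)cc(OCc9ccccc9)c1[C@H](c1ccc(OCc9ccccc9)cc1OCc9ccccc9)C2C(=O)ON1C=CC=CC1=S | intermediate (not isolated)
18 | (10S)-7,9-bis(benzyloxy)-10-[2,4-bis(benzyloxy)phenyl]-2,4-bis(methoxymethoxy)-10,11-dihydro-5H-dibenzo[a,d][7]annulen-5-one | COCOc1cc(OCOC)cc2c1C(=O)c1cc(OCc9ccccc9)cc(OCc9ccccc9)c1[C@H](c1ccc(OCc9ccccc9)cc1OCc9ccccc9)C2 | intermediate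
19 | (10S)-7,9-bis(benzyloxy)-10-[2,4-bis(benzyloxy)phenyl]-2,4-dihydroxy-10,11-dihydro-5H-dibenzo[a,d][7]annulen-5-one | Oc1cc(O)cc2c1C(=O)c1cc(OCc9ccccc9)cc(OCc9ccccc9)c1[C@H](c1ccc(OCc9ccccc9)cc1OCc9ccccc9)C2 | intermediate
20 | (10S)-7,9-bis(benzyloxy)-10-[2,4-bis(benzyloxy)phenyl]-2,4-bis(tert-butoxycarbonyloxy)-10,11-dihydro-5H-dibenzo[a,d][7]annulen-5-one | CC(C)(C)OC(=O)Oc1cc(OC(=O)OC(C)(C)C)cc2c1C(=O)c1cc(OCc9ccccc9)cc(OCc9ccccc9)c1[C@H](c1ccc(OCc9ccccc9)cc1OCc9ccccc9)C2 | intermediate
21 | tetrahydrothiophene | C1CCSC1 | starting material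
22 | 4-(benzyloxy)benzyl bromide | BrCc1ccc(OCc2ccccc2)cc1 | starting material
23 | 1-[4-(benzyloxy)benzyl]tetrahydrothiophenium tetrafluoroborate | c1ccccc1COc1ccc(C[S+]2CCCC2)cc1.F[B-](F)(F)F | intermediate
24 | o-quinone methide from 20 (C11b=O, C10b=C8a; C13b carbonate retained; 7bS) | O=C1C=C(OC(=O)OC(C)(C)C)C=C2C[C@@H](c3ccc(OCc9ccccc9)cc3OCc9ccccc9)c3c(OCc9ccccc9)cc(OCc9ccccc9)cc3C=C12 | intermediate (not isolated)
25 | dihydrofuran-1 tetracycle (7aS,8aS,7bS): trans-dihydrofuran O–C7a–C8a fused at C11b/C10b, C7a bearing 4-(benzyloxy)phenyl, ring A and C7b aryl as benzyl ethers, C13b tert-butyl carbonate | c9ccccc9COc1ccc([C@H]2Oc3cc(OC(=O)OC(C)(C)C)cc5c3[C@@H]2c2cc(OCc9ccccc9)cc(OCc9ccccc9)c2[C@H](c2ccc(OCc9ccccc9)cc2OCc9ccccc9)C5)cc1 | intermediate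
26 | C13b phenol corresponding to 25 | c9ccccc9COc1ccc([C@H]2Oc3cc(O)cc5c3[C@@H]2c2cc(OCc9ccccc9)cc(OCc9ccccc9)c2[C@H](c2ccc(OCc9ccccc9)cc2OCc9ccccc9)C5)cc1 | intermediate
27 | C14b carbaldehyde of 26 (salicylaldehyde) | c9ccccc9COc1ccc([C@H]2Oc3cc(O)c(C=O)c5c3[C@@H]2c2cc(OCc9ccccc9)cc(OCc9ccccc9)c2[C@H](c2ccc(OCc9ccccc9)cc2OCc9ccccc9)C5)cc1 | intermediate
28 | C13b tert-butyl carbonate of 27 | c9ccccc9COc1ccc([C@H]2Oc3cc(OC(=O)OC(C)(C)C)c(C=O)c5c3[C@@H]2c2cc(OCc9ccccc9)cc(OCc9ccccc9)c2[C@H](c2ccc(OCc9ccccc9)cc2OCc9ccccc9)C5)cc1 | intermediate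
29 | isothiocineole [4,7,7-trimethyl-6-thiabicyclo[3.2.1]octane] (one enantiomer; the structures of 29 and 30 do not show its hand) | CC1CCC2CC1SC2(C)C | starting material
30 | S-[4-(benzyloxy)benzyl]isothiocineolium tetrafluoroborate (benzyl group exo on sulfur) | CC1CCC2CC1[S+](Cc1ccc(OCc3ccccc3)cc1)C2(C)C.F[B-](F)(F)F | intermediate
31 | 1,3-bis(benzyloxy)-5-bromobenzene | Brc1cc(OCc2ccccc2)cc(OCc2ccccc2)c1 | starting material
32 | o-quinone methide from 28 (C13b=O, C14b=CH–Ar with Ar = 3,5-bis(benzyloxy)phenyl; 7aS,8aS,7bS) | O=C1C=C2O[C@H](c3ccc(OCc9ccccc9)cc3)[C@@H]3C2=C(C[C@@H](c4ccc(OCc9ccccc9)cc4OCc9ccccc9)c2c(OCc9ccccc9)cc(OCc9ccccc9)cc23)C1=Cc1cc(OCc9ccccc9)cc(OCc9ccccc9)c1 | intermediate (not isolated)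
33 | octa-O-benzyl ether of the target (7aS,8aS,7bS,7cR,8cR) | c9ccccc9COc1ccc([C@H]2Oc3cc4c(c5c3[C@@H]2c2cc(OCc9ccccc9)cc(OCc9ccccc9)c2[C@H](c2ccc(OCc9ccccc9)cc2OCc9ccccc9)C5)[C@@H](c2cc(OCc9ccccc9)cc(OCc9ccccc9)c2)[C@H](c2ccc(OCc9ccccc9)cc2)O4)cc1 | intermediate
34 | CNP0154047.3 (7aS,8aS,7bS,7cR,8cR) | Oc1ccc([C@H]2Oc3cc4c(c5c3[C@@H]2c2cc(O)cc(O)c2[C@H](c2ccc(O)cc2O)C5)[C@@H](c2cc(O)cc(O)c2)[C@H](c2ccc(O)cc2)O4)cc1 | target

**Step count and risks**

Total steps: 20. Longest linear sequence: 15 (steps 1–4, 8–12, 14–17, 19, 20).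

Steps most likely to fail:

1. Step 19. The risk is insufficient facial discrimination when the chiral ylide adds to the o-quinone methide, together with some cis closure, so that the second dihydrofuran forms as a mixture of diastereomers. The fallback sets out from 26 and returns at 33. Henry condensation of 3,5-bis(benzyloxy)benzaldehyde with nitromethane (NH4OAc, AcOH) gives (E)-1,3-bis(benzyloxy)-5-(2-nitrovinyl)benzene F5. An enantioselective Friedel–Crafts alkylation of phenol 26 with F5, catalysed by a cinchona-derived squaramide and directed ortho to the free hydroxyl at C14b, gives the nitroalkane adduct F6 with C8c set by the catalyst. A Nef reaction (KOH, MeOH; then aq. TiCl3/NH4OAc) gives the aldehyde as its lactol F7. Addition of 4-(benzyloxy)phenylmagnesium bromide gives the diol F8. TsOH-catalysed dehydrative closure through the p-alkoxybenzyl cation gives the trans-dihydrofuran 33.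

2. Step 14. The risk is addition of the ylide to the wrong face of the o-quinone methide (C8a epimer), or consumption of the o-quinone methide by reduction or dimerization before it is trapped. The fallback sets out from 20 and returns at 25. Addition of 4-(benzyloxy)benzylmagnesium chloride to the ketone triggers the same carbonate transfer and elimination. The resulting o-quinone methide now carries a CH2 group on C8a and tautomerizes to the o-hydroxystilbene F4. Acid-catalysed cycloisomerization (TsOH, CH2Cl2) proceeds by reversible protonation at C8a and capture of the C7a cation by the phenol. This thermodynamic control should favour the isomer with the C7b aryl group on the convex face and the trans-dihydrofuran, 25.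

3. Step 8. The risk is O-arylation of the enolate, or arylation at carbon that is not followed by acyl transfer, so that no ring expansion occurs. The fallback sets out from 2 and 12 and returns at 15. Triflation of 2 (Tf2O, pyridine) gives 3,5-bis(methoxymethoxy)phenyl trifluoromethanesulfonate F1. α-Arylation of 12 with F1, catalysed by Pd(OAc)2/t-Bu3P (K3PO4, toluene), gives the α-aryl β-keto ester F2. Hydroxide-induced retro-Claisen opening of this non-enolizable β-keto ester (KOH, aq. THF) gives the benzoic acid F3. Intramolecular Friedel–Crafts acylation (TFAA, CH2Cl2, 0 °C) at either of the two equivalent positions ortho to the benzylic carbon forms the C10b–C8a bond and gives 15.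

**Further compounds**

F1 | step 8 | 3,5-bis(methoxymethoxy)phenyl trifluoromethanesulfonate | COCOc1cc(OCOC)cc(OS(=O)(=O)C(F)(F)F)c1
F2 | step 8 | methyl (3S)-4,6-bis(benzyloxy)-3-[2,4-bis(benzyloxy)phenyl]-2-[3,5-bis(methoxymethoxy)phenyl]-1-oxo-2,3-dihydro-1H-indene-2-carboxylate | COC(=O)C1(c2cc(OCOC)cc(OCOC)c2)C(=O)c2cc(OCc9ccccc9)cc(OCc9ccccc9)c2[C@@H]1c1ccc(OCc9ccccc9)cc1OCc9ccccc9
F3 | step 8 | 3,5-bis(benzyloxy)-2-[(1S)-1-[2,4-bis(benzyloxy)phenyl]-2-[3,5-bis(methoxymethoxy)phenyl]-3-methoxy-3-oxopropyl]benzoic acid | COC(=O)C(c1cc(OCOC)cc(OCOC)c1)[C@@H](c1ccc(OCc9ccccc9)cc1OCc9ccccc9)c1c(OCc9ccccc9)cc(OCc9ccccc9)cc1C(=O)O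
F4 | step 14 | (10S)-7,9-bis(benzyloxy)-5-[4-(benzyloxy)benzylidene]-10-[2,4-bis(benzyloxy)phenyl]-4-hydroxy-10,11-dihydro-5H-dibenzo[a,d][7]annulen-2-yl tert-butyl carbonate | Oc1cc(OC(=O)OC(C)(C)C)cc2c1C(=Cc1ccc(OCc9ccccc9)cc1)c1cc(OCc9ccccc9)cc(OCc9ccccc9)c1[C@H](c1ccc(OCc9ccccc9)cc1OCc9ccccc9)C2
F5 | step 19 | (E)-1,3-bis(benzyloxy)-5-(2-nitrovinyl)benzene | O=[N+]([O-])/C=C/c1cc(OCc2ccccc2)cc(OCc2ccccc2)c1
F6 | step 19 | Friedel–Crafts adduct of 26 at C14b: (8cR)-CH[3,5-bis(benzyloxy)phenyl]CH2NO2 | c9ccccc9COc1ccc([C@H]2Oc3cc(O)c([C@@H](c4cc(OCc9ccccc9)cc(OCc9ccccc9)c4)C[N+](=O)[O-])c5c3[C@@H]2c2cc(OCc9ccccc9)cc(OCc9ccccc9)c2[C@H](c2ccc(OCc9ccccc9)cc2OCc9ccccc9)C5)cc1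
F7 | step 19 | lactol (2-hydroxy-2,3-dihydrofuran, anomeric mixture) from Nef reaction of F6 | c9ccccc9COc1ccc([C@H]2Oc3cc4c(c5c3[C@@H]2c2cc(OCc9ccccc9)cc(OCc9ccccc9)c2[C@H](c2ccc(OCc9ccccc9)cc2OCc9ccccc9)C5)[C@@H](c2cc(OCc9ccccc9)cc(OCc9ccccc9)c2)C(O)O4)cc1
F8 | step 19 | phenol-carbinol (diol) from F7 and 4-(benzyloxy)phenylmagnesium bromide (carbinol epimers) | c9ccccc9COc1ccc([C@H]2Oc3cc(O)c([C@@H](c4cc(OCc9ccccc9)cc(OCc9ccccc9)c4)C(O)c4ccc(OCc9ccccc9)cc4)c5c3[C@@H]2c2cc(OCc9ccccc9)cc(OCc9ccccc9)c2[C@H](c2ccc(OCc9ccccc9)cc2OCc9ccccc9)C5)cc1
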